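**Retrosynthetic overview**
- The target is (R)-8-hydroxy-6-methoxy-3-(6-oxoundecyl)isochroman-1-one. The lactone C1–O2 bond is opened to a methyl salicylate carrying a C3 silyl ether, with the side-chain ketone masked as a dioxolane.
- The strategy rests on the benzenoid ring C4a–C5–C6–C7–C8–C8a. C5, C6, C7 and C8, with the C8 hydroxyl and C6 methoxyl oxygens, come from an acetoacetate-derived silyloxy diene. C8a (ester carbon attached) and C4a (C4 methylene attached) are the two carbons of an alkynoate. The bonds C4a–C5 and C8–C8a are cut by a Diels–Alder/aromatisation disconnection.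
- The alkynoate comes from carboxylation of a terminal alkyne made by acetylide opening of an (R)-terminal epoxide. The epoxide is resolved by hydrolytic kinetic resolution, and its carbon chain comes from 7-bromohept-1-ene and hexanoyl chloride.
- Ring order: the benzene ring is formed first (step 9), the δ-lactone ring last (step 10).

Key step: step 9

Assumption: (R,R)-(salen)Co(OAc) (trivalent cobalt; salen = dianion of (R,R)-N,N′-bis(3,5-di-tert-butylsalicylidene)cyclohexane-1,2-diamine) is taken to follow its usual sense with alkyl-substituted terminal epoxides, hydrolysing the (S)-epoxide and leaving the (R)-epoxide; the configuration of 7 would be checked before going on.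

**Step 1**
Reactants: 1 7-bromohept-1-ene; 2 hexanoyl chloride
Product: 4 tridec-12-en-6-one, via hept-6-enylmagnesium bromide 3 (not isolated)
Conditions: Mg, THF, 25–40 °C; then added to 2, Fe(acac)3 (3 mol %), THF, −78 °C → 0 °C
Reagents that add atoms: none
Why: Iron-catalysed acylation of a primary alkyl Grignard reagent by an acid chloride (Fe(acac)3 cross-coupling) should stop at the ketone, because the catalysed coupling is much faster at low temperature than addition of the Grignard reagent to the ketone formed.

**Step 2**
Reactants: 4 tridec-12-en-6-one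
Product: 5 2-(hept-6-en-1-yl)-2-pentyl-1,3-dioxolane
Conditions: HOCH2CH2OH, p-TsOH·H2O (cat.), toluene, reflux, Dean–Stark
Reagents that add atoms: ethylene glycol, OCCO
Why: Acid-catalysed ketalisation driven by azeotropic removal of water masks the ketone against the acetylide and butyllithium used later, and the isolated terminal alkene is inert.

**Step 3**
Reactants: 5 2-(hept-6-en-1-yl)-2-pentyl-1,3-dioxolane
Product: 6 rac-2-[5-(oxiran-2-yl)pentyl]-2-pentyl-1,3-dioxolane
Conditions: mCPBA, NaHCO3 (buffer), CH2Cl2, 0 °C → rt
Reagents that add atoms: mCPBA, O=C(OO)c1cccc(Cl)c1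
Why: Prilezhaev epoxidation of the terminal alkene by the peracid should give the racemic epoxide, with the bicarbonate buffer keeping the dioxolane from acid-catalysed cleavage.

**Step 4**
Reactants: 6 rac-2-[5-(oxiran-2-yl)pentyl]-2-pentyl-1,3-dioxolane
Product: 7 (R)-2-[5-(oxiran-2-yl)pentyl]-2-pentyl-1,3-dioxolane
Conditions: (R,R)-(salen)Co(OAc) (0.5 mol %), H2O (0.55 equiv), THF (minimal), 0 °C → rt; chromatography
Reagents that add atoms: none
Why: In the Jacobsen hydrolytic kinetic resolution the trivalent cobalt salen acetate should hydrolyse the (S)-epoxide selectively at its terminal carbon, leaving the (R)-epoxide, which is easily separated from the polar diol and carries the stereocentre that becomes C3.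

**Step 5**
Reactants: 7 (R)-2-[5-(oxiran-2-yl)pentyl]-2-pentyl-1,3-dioxolane
Product: 8 (R)-10,10-(ethylenedioxy)pentadec-1-yn-4-ol
Conditions: LiC≡CH·H2NCH2CH2NH2, DMSO, rt; then H2O
Reagents that add atoms: lithium acetylide–ethylenediamine complex, [Li]C#C.NCCN
Why: SN2 opening of the epoxide by the acetylide at the unhindered terminal carbon leaves the C–O bond of the stereocentre untouched, so the (R)-homopropargylic alcohol should result with retention of configuration.

**Step 6**
Reactants: 8 (R)-10,10-(ethylenedioxy)pentadec-1-yn-4-ol
Product: 9 (R)-4-(tert-butyldimethylsilyloxy)-10,10-(ethylenedioxy)pentadec-1-yne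
Conditions: TBSCl, imidazole, DMF, rt
Reagents that add atoms: TBSCl, CC(C)(C)[Si](C)(C)Cl
Why: Imidazole-promoted silylation of the secondary alcohol blocks it against acylation in the next step and against premature lactonisation after the cycloaddition.

**Step 7**
Reactants: 9 (R)-4-(tert-butyldimethylsilyloxy)-10,10-(ethylenedioxy)pentadec-1-yne
Product: 11 methyl (R)-5-(tert-butyldimethylsilyloxy)-11,11-(ethylenedioxy)hexadec-2-ynoate, via lithium acetylide of the silyl ether 10 (not isolated)
Conditions: n-BuLi, THF, −78 °C; then ClCO2Me, −78 °C → 0 °C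
Reagents that add atoms: methyl chloroformate, COC(=O)Cl
Why: Deprotonation of the terminal alkyne and C-acylation of the lithium acetylide by the chloroformate is the standard route to alk-2-ynoates, and the silyl ether and dioxolane are stable to butyllithium at low temperature.

**Step 8**
Reactants: 12 methyl (E)-3-methoxybut-2-enoate
Product: 14 1,3-dimethoxy-1-(trimethylsilyloxy)buta-1,3-diene (E/Z mixture), via lithium dienolate 13 (not isolated)
Conditions: LDA, THF, −78 °C; then TMSCl, −78 °C → rt; filtration, distillation
Reagents that add atoms: TMSCl, C[Si](C)(C)Cl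
Why: Vinylogous (γ) deprotonation of the β-methoxy enoate by LDA gives the extended dienolate, and O-silylation of it by the hard silyl chloride should give the silyl ketene acetal diene, which is moisture-sensitive and is used at once.

**Step 9**
Reactants: 11 methyl (R)-5-(tert-butyldimethylsilyloxy)-11,11-(ethylenedioxy)hexadec-2-ynoate; 14 1,3-dimethoxy-1-(trimethylsilyloxy)buta-1,3-diene
Product: 16 methyl 2-hydroxy-4-methoxy-6-[(R)-2-(tert-butyldimethylsilyloxy)-8,8-(ethylenedioxy)tridecyl]benzoate, via cyclohexa-1,4-diene silyl methyl ketal adduct 15 (not isolated)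
Conditions: 14 (3 equiv), neat (or toluene), 110–120 °C, sealed tube; then wet SiO2, CH2Cl2, rt
Reagents that add atoms: none
Why: A thermal, concerted but asynchronous normal-demand [4+2] cycloaddition (the known Diels–Alder aromatisation of 1-alkoxy-1-silyloxy-3-alkoxybutadienes with acetylenic esters to 6-alkyl-4-methoxysalicylates) joins the CH2 terminus of 14 to the β-carbon of the ynoate (C4a–C5) and the ketene-acetal carbon to the α-carbon (C8–C8a), giving the cyclohexa-1,4-diene 15. The carbocycle is closed by this intermolecular cycloaddition, both σ-bonds forming suprafacially across one π-bond of the alkyne. Hydrolysis of the silyl methyl ketal at C8 on wet silica should release trimethylsilanol and methanol and leave a C8 ketone that tautomerises through C5–H to the phenol, so the alkyne supplies the arene oxidation level and no oxidant is needed. No lasting stereocentre is made: the ketal carbon of 15 forms as a mixture and is flattened on aromatisation, while the silyloxy-bearing carbon is a spectator and keeps its (R) configuration. The step needs regioselectivity, and this is secured by matching the most nucleophilic diene carbon (the CH2 terminus, pushed by the 3-methoxy and ketene-acetal oxygens) with the electrophilic β-carbon of the ynoate, which puts the ester between the new hydroxyl and the side chain; the TBS ether and dioxolane are inert to heat and neutral silica.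

**Step 10**
Reactants: 16 methyl 2-hydroxy-4-methoxy-6-[(R)-2-(tert-butyldimethylsilyloxy)-8,8-(ethylenedioxy)tridecyl]benzoate
Product: 18 (R)-8-hydroxy-6-methoxy-3-(6-oxoundecyl)isochroman-1-one, via methyl 2-hydroxy-6-[(R)-2-hydroxy-8-oxotridecyl]-4-methoxybenzoate 17 (not isolated)
Conditions: 48% aq. HF, MeCN, 0 °C → rt; aqueous work-up; then p-TsOH·H2O (cat.), toluene, 80 °C
Reagents that add atoms: water, O
Why: Aqueous HF should cleave the TBS ether and hydrolyse the dioxolane, and acid-catalysed intramolecular transesterification (6-exo-trig lactonisation) of the freed C3 hydroxyl onto the methyl ester then closes the lactone without breaking the C3–O bond, so the (R) configuration is retained.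

**Compound list**
1 | 7-bromohept-1-ene | C=CCCCCCBr | starting material
2 | hexanoyl chloride | CCCCCC(=O)Cl | starting material
3 | hept-6-enylmagnesium bromide | C=CCCCCC[Mg]Br | intermediate
4 | tridec-12-en-6-one | CCCCCC(=O)CCCCCC=C | intermediate
5 | 2-(hept-6-en-1-yl)-2-pentyl-1,3-dioxolane | C=CCCCCCC1(CCCCC)OCCO1 | intermediate
6 | rac-2-[5-(oxiran-2-yl)pentyl]-2-pentyl-1,3-dioxolane | CCCCCC1(CCCCCC2CO2)OCCO1 | intermediate
7 | (R)-2-[5-(oxiran-2-yl)pentyl]-2-pentyl-1,3-dioxolane | CCCCCC1(CCCCC[C@@H]2CO2)OCCO1 | intermediate
8 | (R)-10,10-(ethylenedioxy)pentadec-1-yn-4-ol | C#CC[C@H](O)CCCCCC1(CCCCC)OCCO1 | intermediate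
9 | (R)-4-(tert-butyldimethylsilyloxy)-10,10-(ethylenedioxy)pentadec-1-yne | C#CC[C@H](O[Si](C)(C)C(C)(C)C)CCCCCC1(CCCCC)OCCO1 | intermediate
10 | lithium acetylide of 9 | [Li]C#CC[C@H](O[Si](C)(C)C(C)(C)C)CCCCCC1(CCCCC)OCCO1 | intermediate
11 | methyl (R)-5-(tert-butyldimethylsilyloxy)-11,11-(ethylenedioxy)hexadec-2-ynoate | COC(=O)C#CC[C@H](O[Si](C)(C)C(C)(C)C)CCCCCC1(CCCCC)OCCO1 | intermediate
12 | methyl (E)-3-methoxybut-2-enoate | CO/C(C)=C/C(=O)OC | starting material
13 | lithium 1,3-dimethoxybuta-1,3-dien-1-olate | C=C(OC)C=C(OC)O[Li] | intermediate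
14 | 1,3-dimethoxy-1-(trimethylsilyloxy)buta-1,3-diene (E/Z mixture) | COC(=C)C=C(OC)O[Si](C)(C)C | intermediate
15 | cyclohexa-1,4-diene cycloadduct, silyl methyl ketal at C8 (mixture of epimers at the ketal carbon) | COC(=O)C1=C(C[C@H](O[Si](C)(C)C(C)(C)C)CCCCCC2(CCCCC)OCCO2)CC(OC)=CC1(OC)O[Si](C)(C)C | intermediate
16 | methyl 2-hydroxy-4-methoxy-6-[(R)-2-(tert-butyldimethylsilyloxy)-8,8-(ethylenedioxy)tridecyl]benzoate | COC(=O)c1c(O)cc(OC)cc1C[C@H](O[Si](C)(C)C(C)(C)C)CCCCCC2(CCCCC)OCCO2 | intermediate
17 | methyl 2-hydroxy-6-[(R)-2-hydroxy-8-oxotridecyl]-4-methoxybenzoate | COC(=O)c1c(O)cc(OC)cc1C[C@H](O)CCCCCC(=O)CCCCC | intermediate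
18 | (R)-8-hydroxy-6-methoxy-3-(6-oxoundecyl)isochroman-1-one | CCCCCC(=O)CCCCC[C@@H]1Cc2cc(OC)cc(O)c2C(=O)O1 | target

**Totals**
Total step count: 10. Longest linear sequence: 9 steps (steps 1–7, 9 and 10); the diene of step 8 is a one-step branch.

**Steps most likely to fail**

Step 9. The β-alkyl ynoate is a sluggish dienophile, so the diene may decompose or oligomerise before cycloaddition is complete. The fallback gives up the cycloaddition and attaches a preformed arene; it sets out from epoxide 7 and comes back at target 18. Epoxide 7 would be opened at its terminal carbon by 3,5-dimethoxyphenylmagnesium bromide with catalytic CuI (THF, −30 °C) to give (R)-1-(3,5-dimethoxyphenyl)-8,8-(ethylenedioxy)tridecan-2-ol F1, with the stereocentre untouched. NBS in MeCN at 0 °C should brominate the ring position flanked by the side chain and one methoxyl (para to the other) to give (R)-1-(2-bromo-3,5-dimethoxyphenyl)-8,8-(ethylenedioxy)tridecan-2-ol F2. n-BuLi (2.2 equiv, THF, −78 °C) would form the alkoxide and, by bromine–lithium exchange, the aryllithium, which is trapped with CO2. Acidification with aq. HCl/THF should lactonise the hydroxy acid and remove the dioxolane to give (R)-6,8-dimethoxy-3-(6-oxoundecyl)isochroman-1-one F3. BCl3 in CH2Cl2 (−78 °C → 0 °C) should then cleave only the C8 methyl ether, which is chelated to the lactone carbonyl, and give 18.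

Step 10. Lactonisation may stall because the ester is deactivated by its hydrogen bond to the ortho hydroxyl, and the dioxolane may be only partly hydrolysed or re-formed. The fallback separates the two events and closes the lactone under basic rather than acidic conditions; it sets out from 16 and comes back at 18. TBAF in THF (0 °C → rt) would remove the silyl group, and the alkoxide freed next to the ester should close the lactone to give (R)-8-hydroxy-6-methoxy-3-[5-(2-pentyl-1,3-dioxolan-2-yl)pentyl]isochroman-1-one F4. PPTS in acetone/water at 50 °C would then hydrolyse the dioxolane to give 18.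

Step 1. Over-addition of the Grignard reagent to the ketone, or homocoupling, may erode the acylation. The fallback replaces the acid chloride by an amide whose tetrahedral adduct is stable until work-up; it sets out from 2 and comes back at 4. Hexanoyl chloride 2 with MeNH(OMe)·HCl and Et3N in CH2Cl2 at 0 °C would give N-methoxy-N-methylhexanamide F5. Addition of Grignard reagent 3 (THF, 0 °C) would form the chelated magnesium adduct, which collapses to ketone 4 only on aqueous acid work-up.

**Further compounds**
F1 | step 9 | (R)-1-(3,5-dimethoxyphenyl)-8,8-(ethylenedioxy)tridecan-2-ol | COc1cc(OC)cc(C[C@H](O)CCCCCC2(CCCCC)OCCO2)c1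
F2 | step 9 | (R)-1-(2-bromo-3,5-dimethoxyphenyl)-8,8-(ethylenedioxy)tridecan-2-ol | COc1cc(OC)c(Br)c(C[C@H](O)CCCCCC2(CCCCC)OCCO2)c1
F3 | step 9 | (R)-6,8-dimethoxy-3-(6-oxoundecyl)isochroman-1-one | CCCCCC(=O)CCCCC[C@@H]1Cc2cc(OC)cc(OC)c2C(=O)O1
F4 | step 10 | (R)-8-hydroxy-6-methoxy-3-[5-(2-pentyl-1,3-dioxolan-2-yl)pentyl]isochroman-1-one | CCCCCC1(CCCCC[C@@H]2Cc3cc(OC)cc(O)c3C(=O)O2)OCCO1
F5 | step 1 | N-methoxy-N-methylhexanamide | CCCCCC(=O)N(C)OC
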